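The flask held electrophile and protic impurity in equal amounts, and free base had to release the nucleophile from its protonated form.

    nucleophile + acid set free ⇌ protonated nucleophile, settled at all times (K1 = 6.95 × 10⁵ M⁻¹)
    electrophile + nucleophile ⇌ acid set free + target (K2 = 4.44, k2 = 5.16 M⁻¹ h⁻¹)
    electrophile + protic impurity → quenched substrate (k3 = 2.41 M⁻¹ h⁻¹)
    acid set free + free base ⇌ salt of the base, settled at all times (K4 = 3.2 × 10⁵ M⁻¹)

electrophile 20 mM; protonated nucleophile 50.0 mM; protic impurity 20.0 mM; time 4.0 d

* the concentration of free base at which the part of the electrophile that has reacted at 4.0 d is just 95%, in mM

I compared two amounts. The first was the reach a, the impurity concentration at which the pseudo-first-order lifetime of the electrophile equals the run, a = 1/(k3·t) = 4.32 mM. The second was T, the target needed. I counted two equivalents of free base per target: one to release the nucleophile, one to take up the acid set free. As a simplification, I took T as made at the start, so impurity then exceeded electrophile by T. With r = 1.00 mM of electrophile left at the end, the second-order law counted the lifetimes: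

T/a = ln[(r + T)(cA − T)/(r·cH2)]

Starting from T = a, successive passes gave 6.17 mM, 6.92 mM, 7.11 mM, then 7.15 mM, so the free base came to

14.3 mM

The forecast was lower, at 11.3 mM, and it also counted two: “each target uses two nucleophile equivalents”.

The simulation gave 13.1 mM.

At that charge, two equivalents per target put the ceiling on target at 6.55 mM, which is 1.52 reaches. The impurity step used electrophile at 2.3 times the forward rate of the nucleophile step at 0.504 d, and that ratio rose to 5.9 at 4.00 d, while the nucleophile step had 96% of its turnover behind it after 2.00 d.

All constants are made up.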